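The route rests on closing each pyran ring at C2–C3 (chroman numbering; ring A is the fused benzo ring, ring B the 3-aryl group) while C4 is still a ketone. In a symmetric bis(2-hydroxydeoxybenzoin), an aryl benzyl ketone on each side of the diaryl ether, the ring A phenol oxygen O1 is formylated, and C3, acidified by the C4 carbonyl and by ring B, attacks the formate carbon; loss of water gives the bis-isoflavone, so one operation builds both heterocycles. The C4 carbonyl is a traceless activating group: it makes C3 nucleophilic, then lets a ruthenium transfer hydrogenation with dynamic kinetic resolution set both C3 centres as R, and leaves by hydrogenolysis with the benzyl ethers.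

Key step: step 8

Remark: the two halves of the target are identical and both C3 centres are R, so the molecule is C2-symmetric and is built in two directions from one diaryl ether core; the two-directional coupling of step 7 therefore consumes two molecules of ketone 11 per molecule of core 9.

Step 1
Reactants: 1 1-bromo-4-fluoro-2-methoxybenzene
Product: 3 3-bromo-6-fluoro-2-methoxybenzaldehyde, via aryllithium 2 (not isolated)
Conditions: LiN(iPr)2, THF, −78 °C; DMF, −78 °C to rt; aq. HCl
Reagents that add atoms: N,N-dimethylformamide, CN(C)C=O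
Why: Directed ortho-lithiation should remove the proton flanked by F and OMe, the most acidic one, without exchanging the bromide at −78 °C, and the aryllithium is then formylated by DMF.

Step 2
Reactants: 3 3-bromo-6-fluoro-2-methoxybenzaldehyde
Product: 5 3-bromo-6-hydroxy-2-methoxybenzaldehyde, via sulfonylethyl aryl ether 4 (not isolated)
Conditions: MeSO2CH2CH2OH, NaH, DMF, 0 °C to rt; aq. HCl
Reagents that add atoms: 2-(methylsulfonyl)ethanol, CS(=O)(=O)CCO
Why: Nucleophilic aromatic substitution (SNAr) of the fluoride ortho to the formyl group by the alkoxide, then E1cB loss of methyl vinyl sulfone, should give the phenol with a hydroxide surrogate that avoids a Cannizzaro reaction.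

Step 3
Reactants: 3 3-bromo-6-fluoro-2-methoxybenzaldehyde; 5 3-bromo-6-hydroxy-2-methoxybenzaldehyde
Product: 6 6,6'-oxybis(3-bromo-2-methoxybenzaldehyde)
Conditions: K2CO3, DMF, 110 °C
Reagents that add atoms: none
Why: SNAr diaryl ether synthesis, in which the phenoxide of 5 displaces the fluoride of 3 activated by its ortho formyl group, while the bromides, meta to the formyl groups, should stay untouched.

Step 4
Reactants: 6 6,6'-oxybis(3-bromo-2-methoxybenzaldehyde)
Product: 8 6,6'-oxybis(3-bromo-2-methoxyphenol), via ring B bis(formate) 7 (not isolated)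
Conditions: mCPBA, NaHCO3, CH2Cl2, rt; then K2CO3, MeOH, rt
Reagents that add atoms: 3-chloroperoxybenzoic acid (mCPBA), OOC(=O)c1cccc(Cl)c1
Why: Baeyer–Villiger oxidation in the Dakin sense, in which the doubly ortho-oxygenated aryl group migrates, followed by methanolysis of the formates, should turn both formyl groups into the future ring B hydroxyls.

Step 5
Reactants: 8 6,6'-oxybis(3-bromo-2-methoxyphenol)
Product: 9 1,1'-oxybis[2-(benzyloxy)-4-bromo-3-methoxybenzene]
Conditions: BnBr, K2CO3, DMF, 60 °C
Reagents that add atoms: benzyl bromide, BrCc1ccccc1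
Why: Williamson ether synthesis masks the two ring B phenols as benzyl ethers until the final hydrogenolysis.

Step 6
Reactants: 10 1-[4-(benzyloxy)-2-hydroxyphenyl]ethan-1-one
Product: 11 1-[4-(benzyloxy)-2-(methoxymethoxy)phenyl]ethan-1-one
Conditions: NaH, MOMCl, DMF, 0 °C to rt
Reagents that add atoms: chloromethyl methyl ether, COCCl
Why: Williamson-type O-alkylation of the sodium phenoxide gives a MOM ether that is inert to the strong base of step 7 and can be removed without touching benzyl ethers.

Step 7
Reactants: 9 1,1'-oxybis[2-(benzyloxy)-4-bromo-3-methoxybenzene]; 11 1-[4-(benzyloxy)-2-(methoxymethoxy)phenyl]ethan-1-one (two molecules, one for each aryl bromide of 9)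
Product: 13 2,2'-[oxybis(3-(benzyloxy)-2-methoxy-4,1-phenylene)]bis{1-[4-(benzyloxy)-2-hydroxyphenyl]ethan-1-one}, via bis(MOM ether) 12 (not isolated)
Conditions: 11 (2.2 equiv), Pd2(dba)3, XPhos, NaOtBu, toluene, 80 °C; then 3 M HCl, MeOH/THF, 50 °C
Reagents that add atoms: 1-[4-(benzyloxy)-2-(methoxymethoxy)phenyl]ethan-1-one (the second molecule of 11 that the two-fold coupling consumes), CC(=O)c1ccc(OCc2ccccc2)cc1OCOC
Why: Two-fold palladium-catalysed ketone α-arylation (Buchwald–Hartwig type, zerovalent palladium cycle), in which one methyl ketone enolate of 11 couples at each of the two aryl bromides of 9 and the ortho methoxy group and the bulky ligand should stop each ketone at monoarylation, is followed by acid cleavage of the two MOM acetals to free the chelated ring A phenols.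

Step 8
Reactants: 13 2,2'-[oxybis(3-(benzyloxy)-2-methoxy-4,1-phenylene)]bis{1-[4-(benzyloxy)-2-hydroxyphenyl]ethan-1-one}
Product: 16 3,3'-[oxybis(3-(benzyloxy)-2-methoxy-4,1-phenylene)]bis[7-(benzyloxy)-4H-chromen-4-one], via ring A bis(formate) 14 (not isolated), via bis(2-hydroxyisoflavanone) 15 (not isolated)
Conditions: HCO2H, CDI, THF, 0 °C to rt; then 13, rt to 60 °C
Reagents that add atoms: N-formylimidazole, O=Cn1ccnc1 (made in the flask from formic acid, OC=O, with 1,1'-carbonyldiimidazole)
Why: N-Formylimidazole should acylate the only free hydroxyl, the chelated ring A phenol O1–H, to give the aryl formate 14; imidazole then enolises the ketone, C3 adds to the formate carbonyl to give the cyclic hemiacetal 15, and loss of water gives the 4-pyranone. The closest known reaction type is the Kostanecki–Robinson annulation in its formyl version, the synthesis of isoflavones from 2-hydroxydeoxybenzoins with formylating agents. Each pyranone ring closes by C2–C3 bond formation in a 6-(enolendo)-exo-trig aldol-type addition. No stereocentre survives the step, since C2 and C3 of 15 become sp2; C3 is set in step 9. The step needs O-formylation to precede C–C bond formation and both halves to react: the neutral acyl imidazole can acylate only the phenol (all other hydroxyls are benzylated and the ketone is not enolised before O-acylation), C3 is the only enolisable carbon (α to the C4 ketone, benzylic to ring B), and aromatisation to the pyranone drives each closure forward.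

Step 9
Reactants: 16 3,3'-[oxybis(3-(benzyloxy)-2-methoxy-4,1-phenylene)]bis[7-(benzyloxy)-4H-chromen-4-one]
Product: 18 (3R,4R,3'R,4'R)-3,3'-[oxybis(3-(benzyloxy)-2-methoxy-4,1-phenylene)]bis[7-(benzyloxy)chroman-4-ol], via bis(isoflavanone) 17 (not isolated)
Conditions: RuCl[(R,R)-TsDPEN](p-cymene), HCO2H/Et3N (5:2), EtOAc/DMF, 45 °C
Reagents that add atoms: none
Why: In this Noyori–Ikariya asymmetric transfer hydrogenation the ruthenium hydride should first reduce C2=C3 of each pyranone by 1,4-addition, the resulting isoflavanone 17 epimerises at C3 under Et3N, and the (R,R) catalyst reduces the C4 ketone of the (3R) epimer faster from the face anti to the aryl group (dynamic kinetic resolution), which by the aryl ketone model gives 4R and hence the cis (3R,4R) alcohol in each independent half.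

Step 10
Reactants: 18 (3R,4R,3'R,4'R)-3,3'-[oxybis(3-(benzyloxy)-2-methoxy-4,1-phenylene)]bis[7-(benzyloxy)chroman-4-ol]
Product: 19 (3R,3'R)-3,3'-[oxybis(3-hydroxy-2-methoxy-4,1-phenylene)]bis(chroman-7-ol)
Conditions: H2 (3 bar), Pd(OH)2/C, EtOAc/EtOH, AcOH, rt
Reagents that add atoms: none
Why: Heterogeneous hydrogenolysis should cleave the four benzyl ethers and the two benzylic C4–O bonds (activated by the para O7 and the ortho O1) without involving C3, which keeps its R configuration.

Compound list
1 | 1-bromo-4-fluoro-2-methoxybenzene (2-bromo-5-fluoroanisole) | COc1cc(F)ccc1Br | starting material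
2 | (3-bromo-6-fluoro-2-methoxyphenyl)lithium, not isolated | [Li]c1c(OC)c(Br)ccc1F | intermediate
3 | 3-bromo-6-fluoro-2-methoxybenzaldehyde | COc1c(Br)ccc(F)c1C=O | intermediate
4 | 3-bromo-2-methoxy-6-[2-(methylsulfonyl)ethoxy]benzaldehyde, not isolated | COc1c(Br)ccc(OCCS(C)(=O)=O)c1C=O | intermediate
5 | 3-bromo-6-hydroxy-2-methoxybenzaldehyde | COc1c(Br)ccc(O)c1C=O | intermediate
6 | 6,6'-oxybis(3-bromo-2-methoxybenzaldehyde) | COc1c(Br)ccc(Oc2ccc(Br)c(OC)c2C=O)c1C=O | intermediate
7 | 6,6'-oxybis(3-bromo-2-methoxyphenyl) diformate, not isolated | COc1c(Br)ccc(Oc2ccc(Br)c(OC)c2OC=O)c1OC=O | intermediate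
8 | 6,6'-oxybis(3-bromo-2-methoxyphenol) | COc1c(Br)ccc(Oc2ccc(Br)c(OC)c2O)c1O | intermediate
9 | 1,1'-oxybis[2-(benzyloxy)-4-bromo-3-methoxybenzene] | COc1c(Br)ccc(Oc2ccc(Br)c(OC)c2OCc2ccccc2)c1OCc1ccccc1 | intermediate
10 | 1-[4-(benzyloxy)-2-hydroxyphenyl]ethan-1-one | CC(=O)c1ccc(OCc2ccccc2)cc1O | starting material
11 | 1-[4-(benzyloxy)-2-(methoxymethoxy)phenyl]ethan-1-one | CC(=O)c1ccc(OCc2ccccc2)cc1OCOC | intermediate
12 | 2,2'-[oxybis(3-(benzyloxy)-2-methoxy-4,1-phenylene)]bis{1-[4-(benzyloxy)-2-(methoxymethoxy)phenyl]ethan-1-one}, not isolated | COCOc1cc(OCc2ccccc2)ccc1C(=O)Cc1ccc(Oc2ccc(CC(=O)c3ccc(OCc4ccccc4)cc3OCOC)c(OC)c2OCc2ccccc2)c(OCc2ccccc2)c1OC | intermediate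
13 | 2,2'-[oxybis(3-(benzyloxy)-2-methoxy-4,1-phenylene)]bis{1-[4-(benzyloxy)-2-hydroxyphenyl]ethan-1-one} | Oc1cc(OCc2ccccc2)ccc1C(=O)Cc1ccc(Oc2ccc(CC(=O)c3ccc(OCc4ccccc4)cc3O)c(OC)c2OCc2ccccc2)c(OCc2ccccc2)c1OC | intermediate
14 | bis(formate ester) of 13 at both ring A phenols, not isolated | O=COc1cc(OCc2ccccc2)ccc1C(=O)Cc1ccc(Oc2ccc(CC(=O)c3ccc(OCc4ccccc4)cc3OC=O)c(OC)c2OCc2ccccc2)c(OCc2ccccc2)c1OC | intermediate
15 | 3,3'-[oxybis(3-(benzyloxy)-2-methoxy-4,1-phenylene)]bis[7-(benzyloxy)-2-hydroxychroman-4-one], mixture of stereoisomers, not isolated | OC1Oc2cc(OCc3ccccc3)ccc2C(=O)C1c1ccc(Oc2ccc(C3C(O)Oc4cc(OCc5ccccc5)ccc4C3=O)c(OC)c2OCc2ccccc2)c(OCc2ccccc2)c1OC | intermediate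
16 | 3,3'-[oxybis(3-(benzyloxy)-2-methoxy-4,1-phenylene)]bis[7-(benzyloxy)-4H-chromen-4-one] | O=c1c(-c2ccc(Oc3ccc(-c4coc5cc(OCc6ccccc6)ccc5c4=O)c(OC)c3OCc3ccccc3)c(OCc3ccccc3)c2OC)coc2cc(OCc3ccccc3)ccc12 | intermediate
17 | 3,3'-[oxybis(3-(benzyloxy)-2-methoxy-4,1-phenylene)]bis[7-(benzyloxy)chroman-4-one], interconverting C3 epimers, not isolated | O=C1c2ccc(OCc3ccccc3)cc2OCC1c1ccc(Oc2ccc(C3COc4cc(OCc5ccccc5)ccc4C3=O)c(OC)c2OCc2ccccc2)c(OCc2ccccc2)c1OC | intermediate
18 | (3R,4R,3'R,4'R)-3,3'-[oxybis(3-(benzyloxy)-2-methoxy-4,1-phenylene)]bis[7-(benzyloxy)chroman-4-ol], cis in each ring | O[C@H]1c2ccc(OCc3ccccc3)cc2OC[C@H]1c1ccc(Oc2ccc([C@@H]3COc4cc(OCc5ccccc5)ccc4[C@@H]3O)c(OC)c2OCc2ccccc2)c(OCc2ccccc2)c1OC | intermediate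
19 | (3R,3'R)-3,3'-[oxybis(3-hydroxy-2-methoxy-4,1-phenylene)]bis(chroman-7-ol) | COc1c([C@@H]2COc3cc(O)ccc3C2)ccc(Oc2ccc([C@@H]3COc4cc(O)ccc4C3)c(OC)c2O)c1O | target

Total step count: 10 steps.
Longest linear sequence: 9 steps (steps 1, 2, 3, 4, 5, 7, 8, 9, 10, from 1 to 19).

Steps most likely to fail

Step 8 (double annulation). The formyl group may be transferred back to imidazole or to traces of water faster than the intramolecular aldol addition, or only one half may cyclise. The fallback sets out from 13 and changes the C1 electrophile from an acyl to an alkyl carbon: diiodomethane (ICI) and K2CO3 in DMF at 60 °C should alkylate each chelated phenoxide to the bis(iodomethyl aryl ether) F1, which is not isolated. The C3 enolate then displaces iodide in a 6-(enolendo)-exo-tet closure, again forming C2–C3, to give the bis(isoflavanone) 17, where the fallback comes back to the route. Compound 17 is then carried through the conditions of step 9 and enters at the dynamic kinetic resolution.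

Step 7 (double α-arylation). The product enolate may be arylated a second time, the second bromide may couple incompletely, or reductive debromination may compete. The fallback sets out from 9 and builds the ketone by acylating ring A instead of arylating an enolate. Two-fold decarboxylative cyanomethylation with potassium cyanoacetate (N#CCC(=O)[O-].[K+]; [Pd(allyl)Cl]2, SPhos, mesitylene, 140 °C) should give the bis(arylacetonitrile) F2. Houben–Hoesch acylation of resorcinol (Oc1cccc(O)c1, two molecules per molecule of F2) with F2 (ZnCl2, HCl gas, Et2O, 0 °C) should give the bis(ketiminium chloride) F3, which is hydrolysed in hot water without isolation to the bis(2,4-dihydroxyphenyl ketone) F4. Benzylation of the non-chelated para hydroxyl of each ring A (BnBr, K2CO3, acetone, reflux) then comes back to the route at 13.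

Step 10 (global hydrogenolysis). Under the acidic conditions C4 may ionise and eliminate towards C3 to an isoflav-3-ene that is re-hydrogenated without facial control, eroding the C3 configuration, or the C4–O cleavage may stall. The fallback sets out from 18 and removes the C4 oxygens by a radical path that cannot touch C3. NaH, CS2 and MeI in THF should give the bis(S-methyl xanthate) F5; Bu3SnH and AIBN in toluene at 90 °C (Barton–McCombie deoxygenation) should give the tetra-O-benzyl isoflavan F6. Neutral hydrogenolysis of the four benzyl ethers (H2, Pd/C, EtOAc/MeOH, rt) then comes back to the route at 19.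

Further compounds
F1 | step 8 | 2,2'-[oxybis(3-(benzyloxy)-2-methoxy-4,1-phenylene)]bis{1-[4-(benzyloxy)-2-(iodomethoxy)phenyl]ethan-1-one}, not isolated | ICOc1cc(OCc2ccccc2)ccc1C(=O)Cc1ccc(Oc2ccc(CC(=O)c3ccc(OCc4ccccc4)cc3OCI)c(OC)c2OCc2ccccc2)c(OCc2ccccc2)c1OC
F2 | step 7 | 2,2'-[oxybis(3-(benzyloxy)-2-methoxy-4,1-phenylene)]diacetonitrile | N#CCc1ccc(Oc2ccc(CC#N)c(OC)c2OCc2ccccc2)c(OCc2ccccc2)c1OC
F3 | step 7 | bis(ketiminium chloride) from F2 and resorcinol, not isolated | [Cl-].[Cl-].[NH2+]=C(Cc1ccc(Oc2ccc(CC(=[NH2+])c3ccc(O)cc3O)c(OC)c2OCc2ccccc2)c(OCc2ccccc2)c1OC)c1ccc(O)cc1O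
F4 | step 7 | 2,2'-[oxybis(3-(benzyloxy)-2-methoxy-4,1-phenylene)]bis[1-(2,4-dihydroxyphenyl)ethan-1-one] | O=C(Cc1ccc(Oc2ccc(CC(=O)c3ccc(O)cc3O)c(OC)c2OCc2ccccc2)c(OCc2ccccc2)c1OC)c1ccc(O)cc1O
F5 | step 10 | bis(O-alkyl S-methyl xanthate) of 18 at both C4 oxygens, (3R,4R,3'R,4'R) | CSC(=S)O[C@H]1c2ccc(OCc3ccccc3)cc2OC[C@H]1c1ccc(Oc2ccc([C@@H]3COc4cc(OCc5ccccc5)ccc4[C@@H]3OC(=S)SC)c(OC)c2OCc2ccccc2)c(OCc2ccccc2)c1OC
F6 | step 10 | (3R,3'R)-3,3'-[oxybis(3-(benzyloxy)-2-methoxy-4,1-phenylene)]bis[7-(benzyloxy)chromane] | COc1c([C@@H]2COc3cc(OCc4ccccc4)ccc3C2)ccc(Oc2ccc([C@@H]3COc4cc(OCc5ccccc5)ccc4C3)c(OC)c2OCc2ccccc2)c1OCc1ccccc1
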